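## Analysis of the target

Compound 10, (2S)-5,7-dimethoxy-2-(3,4,5-trimethoxyphenyl)chroman-4-one, is a fully O-methylated flavanone. Benzo ring A (C4a, C5 to C8, C8a, with methoxyls on C5 and C7) is fused to the dihydropyranone ring C (O1, C2, C3, C4, C4a, C8a), and C2 carries ring B, a 3,4,5-trimethoxyphenyl group. C2 is the only stereocentre; it is S, benzylic to ring B, bonded to the aryl ether oxygen O1 and β to the C4 ketone. This makes it fragile: enolisation towards C3 lets O1 leave as a phenoxide (retro-oxa-Michael opening to the 2'-hydroxychalcone), so base, and more slowly acid, racemise the compound once the ketone exists. Both arenes are electron rich, C6 and C8 of ring A are open to electrophiles, and the C4 carbonyl carbon, flanked by C5–OMe and conjugated with three oxygen donors, is a weak electrophile. The difficulty is therefore to set one labile C–O stereocentre with absolute control and then reach the ketone without exposing it to base. The plan rests on cutting ring C twice, at O1–C2 and at C3–C4. O1, C8a, C4a and C4 then lie in a salicylaldehyde that already holds ring A, and C2, C3 and ring B lie in a cinnamaldehyde whose formyl carbon becomes a removable substituent on C3.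

## Retrosynthetic reasoning

**10 to 9 (C4 oxidation level).** The ketone is taken back to the secondary alcohol 9. The carbonyl is what makes C2 labile, so it should appear last and under neutral conditions. The forward step only has to oxidise a benzylic alcohol without acid or base strong enough to open ring C; the C4 configuration of 9 is irrelevant.

**9 to 7 (C4–O bond).** Cutting the C4–O bond leaves the C3=C4 alkene of the 2H-chromene 7. The forward reaction is a Markovnikov hydration that must place oxygen on C4 and not on C3. A radical pathway secures this, because a radical at C4 is benzylic to ring A while one at C3 has no stabilisation. Ionic hydration is avoided: acid would ionise the doubly benzylic, allylic C2–O1 bond, and electrophilic metal salts would attack ring A.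

**7 to 6 (C3–CHO bond).** A formyl group is placed on C3, giving the chromene aldehyde 6. This carbon is what makes C3 nucleophilic (as an enamine) and C2 electrophilic (as an iminium β carbon) in the ring-forming step. The forward decarbonylation must leave the double bond at C3=C4 and must not disturb C2.

**6 to 1 and 2 (O1–C2 and C3–C4).** Both ring C bonds are cut at once, giving the salicylaldehyde 1 (ring A, O1, C4) and the cinnamaldehyde 2 (C2, C3, ring B, formyl carbon). Both are purchasable and carry every methoxy group, so no protecting group or late methylation is needed. The polarity is matched: phenol oxygen to the β carbon of the enal, enal α carbon to the aryl aldehyde. The forward step has to choose one face of the β carbon under control of a chiral secondary amine, favour conjugate O-addition, and finish with an irreversible dehydration so that the reversible C–O bond formation cannot erode C2.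

## Alternatives that were turned down

**Alternative 1: biomimetic Claisen closure of ring A.**
- Disconnection: C4a–C5, with ring A unravelled into a polyketide chain. The substrate is methyl 3-oxo-4-[(2S)-4-oxo-2-(3,4,5-trimethoxyphenyl)-3,4-dihydro-2H-pyran-6-yl]butanoate A1, which already holds O1, C2, C3, C4, C4a and C8a.
- Forward key step: the dienolate of A1 attacks the terminal ester through C4a, and the new six-membered carbocycle enolises to the arene, giving (2S)-5,7-dihydroxy-2-(3,4,5-trimethoxyphenyl)chroman-4-one A2.
- For: C2 would be set early on a simple dihydropyranone, for instance by an asymmetric hetero-Diels–Alder reaction of the ring B aldehyde. That reaction class is irreversible and dependable, and on this point the alternative is stronger than a reversible oxa-Michael addition.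
- Against: A1 is several steps from purchasable material. Its dienolate is made with strong base in a ring whose C3 enolate can expel O1 and racemise C2. The product A2 has two free phenols, and the C5 hydroxyl is chelated to the C4 carbonyl; it methylates only under basic, forcing conditions, which is the treatment a flavanone tolerates least.
- Comparison: the route builds an arene that can be bought with both methyl ethers in place, and it is clearly longer. The chosen route gives up the irreversible stereo-setting step but never puts base on the ketone.

**Alternative 2: dithiane linchpin.**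
- Disconnection: C3–C4 and O1–C8a. C4 is an acyl anion equivalent, 2-(2-fluoro-4,6-dimethoxyphenyl)-1,3-dithiane A3. C2, C3 and ring B come from (R)-2-(3,4,5-trimethoxyphenyl)oxirane A4.
- Forward key step: lithiated A3 opens A4 at its CH2 carbon, and the alkoxide formed at C2 displaces the ortho fluoride in the same flask, giving (2S)-5,7-dimethoxy-2-(3,4,5-trimethoxyphenyl)spiro[chromane-4,2'-[1,3]dithiane] A5. Unmasking gives 10.
- For: it is convergent, the ketone stays masked, and C2 comes from an epoxide of secure configuration and takes part in neither bond formation. On stereochemical certainty it is stronger than the chosen route.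
- Against: the fluoroarene of A3 carries two methoxy donors and no acceptor, so the ring closure lacks the activation an addition–elimination at an arene needs. The aryl C–H between fluorine and methoxyl in A3 is an acidic ortho-metalation site, so the base can metalate the ring and open an aryne pathway. The electron-rich A4 tends to open at its benzylic carbon or rearrange under lithium ion assistance. Unmasking A5 needs soft electrophiles or oxidants, to which C6 and C8 of ring A are exposed.
- Comparison: with A3 and A4 each to be prepared, the sequence runs to about seven steps against four. The chosen route instead closes ring C with a phenol that is already on the arene.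

**Alternative 3: enol ether ring-closing metathesis.**
- Disconnection: the C3=C4 alkene, after O1–C2. The substrate is tert-butyl[(1-{2,4-dimethoxy-6-[(1S)-1-(3,4,5-trimethoxyphenyl)prop-2-en-1-yl]oxyphenyl}ethenyl)oxy]dimethylsilane A6. Its C2 centre would come from an iridium-catalysed allylic etherification of a phenolic acetophenone, followed by enol silylation.
- Forward key step: a ruthenium alkylidene joins the vinyl group on C2 to the enol ether carbon C4 with release of a volatile alkene, giving (2S)-4-(tert-butyldimethylsilyloxy)-5,7-dimethoxy-2-(3,4,5-trimethoxyphenyl)-2H-chromene A7, the silyl enol ether of 10.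
- For: the C4 oxygen is present from the start, and the ketone is unveiled by the mildest possible hydrolysis, with no decarbonylation, hydration or oxidant. In the endgame this alternative is stronger than the chosen route.
- Against: the metathesis must engage a 1,1-disubstituted, electron-rich silyl enol ether next to a 2,6-disubstituted arene and form a trisubstituted alkene. If the catalyst loads on the enol ether it forms an unreactive heteroatom-stabilised carbene. The etherification needs an ortho-acyl phenoxide, chelated and weakly nucleophilic. Enol silylation puts base on a compound whose C2–H is benzylic, allylic and α to oxygen.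
- Comparison: counting the preparation of the allylic electrophile, it needs about six steps. The chosen route assembles all skeletal bonds and the stereocentre from two purchasable aldehydes in one metal-free catalytic step, at the price of three adjustment steps.

Key step: step 1

Remark: the sense of induction in step 1 is derived from the accepted shielding model for diarylprolinol silyl ether iminium ions, not from a measured result. The C4 configuration of 8 and 9 is left open because step 4 removes it.

## Route

**Step 1**
Reactants: 1 2-hydroxy-4,6-dimethoxybenzaldehyde; 2 (E)-3-(3,4,5-trimethoxyphenyl)prop-2-enal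
Product: 6 (2R)-5,7-dimethoxy-2-(3,4,5-trimethoxyphenyl)-2H-chromene-3-carbaldehyde, via iminium benzoate 3 (not isolated), via oxa-Michael enamine 4 (not isolated), via aldol iminium benzoate 5 (not isolated)
Conditions: (S)-2-[diphenyl(trimethylsilyloxy)methyl]pyrrolidine (20 mol %), PhCO2H (20 mol %), 4 Å MS, PhMe, rt
Reagents that add atoms: none
Why: Domino oxa-Michael/aldol condensation under iminium then enamine catalysis, the known aminocatalytic route from salicylaldehydes and enals to 2H-chromene-3-carbaldehydes. The amine condenses with the unhindered enal 2, not with the deactivated, hydrogen-bonded aryl aldehyde of 1, to give the E,s-trans iminium ion 3, and the phenol oxygen of 1 adds to its β carbon (O1–C2) to give enamine 4. The α carbon of 4 then attacks the neighbouring aryl aldehyde in a 6-exo-trig (enol-exo) aldol closure (C3–C4) to 5, and loss of water followed by hydrolysis releases 6 and the catalyst. C2 is the only stereocentre that survives; the diphenyl(trimethylsilyloxy)methyl group of the S catalyst covers the Re face of the β carbon, so oxygen should enter from the Si face, which is 2R in 6 and becomes 2S once the formyl group is gone. Because the oxa-Michael step is reversible, the irreversible dehydration drains 4 forward, and an enamine of the wrong configuration can revert instead of accumulating. O-attack is favoured over C-attack by ring A because the formyl group deactivates the arene of 1 while its ortho oxygen is placed for six-membered ring formation; 1,2-adducts form reversibly and lead nowhere. The sieves and the weak carboxylic acid speed iminium formation and dehydration without making the medium acidic enough to ionise the benzylic C2–O1 bond.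

**Step 2**
Reactants: 6 (2R)-5,7-dimethoxy-2-(3,4,5-trimethoxyphenyl)-2H-chromene-3-carbaldehyde
Product: 7 (2S)-5,7-dimethoxy-2-(3,4,5-trimethoxyphenyl)-2H-chromene
Conditions: RhCl(PPh3)3 (1.1 equiv), degassed PhMe, 90–110 °C, Ar, dark
Reagents that add atoms: none
Why: Tsuji–Wilkinson decarbonylation: the formyl C–H bond adds to monovalent rhodium, CO migrates from the acyl group to the metal, and C–H reductive elimination gives the alkene with the double bond kept at C3=C4; the firmly bound CO in RhCl(CO)(PPh3)2 is why a full equivalent is used, which allows the lowest workable temperature. C2 is not part of the reacting array and keeps its arrangement (named 2S now because C3 loses rank); exclusion of light and acid guards against ring opening of the 2H-chromene.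

**Step 3**
Reactants: 7 (2S)-5,7-dimethoxy-2-(3,4,5-trimethoxyphenyl)-2H-chromene
Product: 9 (2S)-5,7-dimethoxy-2-(3,4,5-trimethoxyphenyl)chroman-4-ol as a mixture of C4 epimers, via C4 hydroperoxide 8 (not isolated)
Conditions: Mn(dpm)3 (15 mol %), PhSiH3, O2 (1 atm), iPrOH/CH2Cl2, 0 °C to rt; then PPh3
Reagents that add atoms: dioxygen, O=O
Why: Mukaiyama-type hydrogen-atom-transfer hydration: a manganese hydride formed from Mn(dpm)3 and PhSiH3 gives a hydrogen atom to C3, because the radical then sits at C4, benzylic to ring A and stabilised by O1, C5–OMe and C7–OMe; O2 traps it to hydroperoxide 8 and PPh3 cleaves the O–O bond. The neutral conditions leave C2 untouched; the new C4 centre forms unselectively and is erased in step 4, and any ketone 10 formed directly is carried along.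

**Step 4**
Reactants: 9 (2S)-5,7-dimethoxy-2-(3,4,5-trimethoxyphenyl)chroman-4-ol (both C4 epimers)
Product: 10 (2S)-5,7-dimethoxy-2-(3,4,5-trimethoxyphenyl)chroman-4-one
Conditions: DMP (1.3 equiv), NaHCO3, CH2Cl2, 0 °C to rt
Reagents that add atoms: none
Why: Oxidation of a secondary benzylic alcohol with the hypervalent iodine reagent DMP (1,1,1-triacetoxy-1,1-dihydro-1,2-benziodoxol-3(1H)-one) under bicarbonate buffering; ligand exchange at iodine and internal deprotonation need neither strong acid nor base, so ring C is not opened by retro-oxa-Michael reaction and C2 stays S. Both C4 epimers converge on 10, and the buffer keeps the ionisable alcohol 9 from losing its hydroxyl at C4.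

## Compound list

1 | 2-hydroxy-4,6-dimethoxybenzaldehyde | COc1cc(O)c(C=O)c(OC)c1 | starting material
2 | (E)-3-(3,4,5-trimethoxyphenyl)prop-2-enal | COc1cc(/C=C/C=O)cc(OC)c1OC | starting material
3 | (2S)-2-[diphenyl(trimethylsilyloxy)methyl]-1-[(E)-3-(3,4,5-trimethoxyphenyl)prop-2-en-1-ylidene]pyrrolidinium benzoate | COc1cc(/C=C/C=[N+]2CCC[C@H]2C(c2ccccc2)(c2ccccc2)O[Si](C)(C)C)cc(OC)c1OC.[O-]C(=O)c1ccccc1 | intermediate
4 | 2-{[(1S,2E)-3-{(2S)-2-[diphenyl(trimethylsilyloxy)methyl]pyrrolidin-1-yl}-1-(3,4,5-trimethoxyphenyl)prop-2-en-1-yl]oxy}-4,6-dimethoxybenzaldehyde | COc1cc(OC)c(C=O)c(c1)O[C@H](c1cc(OC)c(OC)c(OC)c1)/C=C/N1CCC[C@H]1C(c1ccccc1)(c1ccccc1)O[Si](C)(C)C | intermediate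
5 | (2S)-2-[diphenyl(trimethylsilyloxy)methyl]-1-{[(2S)-4-hydroxy-5,7-dimethoxy-2-(3,4,5-trimethoxyphenyl)chroman-3-yl]methylidene}pyrrolidinium benzoate (C3 and C4 not defined) | COc1cc(OC)c2c(c1)O[C@H](c1cc(OC)c(OC)c(OC)c1)C(C=[N+]1CCC[C@H]1C(c1ccccc1)(c1ccccc1)O[Si](C)(C)C)C2O.[O-]C(=O)c1ccccc1 | intermediate
6 | (2R)-5,7-dimethoxy-2-(3,4,5-trimethoxyphenyl)-2H-chromene-3-carbaldehyde | COc1cc(OC)c2c(c1)O[C@H](c1cc(OC)c(OC)c(OC)c1)C(C=O)=C2 | intermediate
7 | (2S)-5,7-dimethoxy-2-(3,4,5-trimethoxyphenyl)-2H-chromene | COc1cc(OC)c2c(c1)O[C@H](c1cc(OC)c(OC)c(OC)c1)C=C2 | intermediate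
8 | (2S)-4-hydroperoxy-5,7-dimethoxy-2-(3,4,5-trimethoxyphenyl)chroman (C4 epimers) | COc1cc(OC)c2c(c1)O[C@H](c1cc(OC)c(OC)c(OC)c1)CC2OO | intermediate
9 | (2S)-5,7-dimethoxy-2-(3,4,5-trimethoxyphenyl)chroman-4-ol (C4 epimers) | COc1cc(OC)c2c(c1)O[C@H](c1cc(OC)c(OC)c(OC)c1)CC2O | intermediate
10 | (2S)-5,7-dimethoxy-2-(3,4,5-trimethoxyphenyl)chroman-4-one | COc1cc(OC)c2c(c1)O[C@H](c1cc(OC)c(OC)c(OC)c1)CC2=O | target

## Step count and least certain steps

Total step count: 4. Longest linear sequence: 4 steps (from 1 or 2 to 10).

**Step 1 (key step).**
- What may go wrong: the aldol closure may be slow, because the aldehyde of 1 sits between a hydroxyl and a methoxyl and is deactivated by three oxygen donors. Enamine 4 would then revert by retro-oxa-Michael reaction instead of cyclising, giving low conversion. Enantiopurity could also erode, through the same reversibility or through slow ionisation of the benzylic C2–O1 bond of 6 in the presence of the acid co-catalyst. If the absolute sense of induction proves opposite to the shielding model, the R catalyst is used in the same way.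
- Fallback (sets out from 1 and 2, rejoins at 7): 2 is reduced with NaBH4 and CeCl3·7H2O in MeOH at 0 °C to (E)-3-(3,4,5-trimethoxyphenyl)prop-2-en-1-ol F1. Acylation with ClCO2Me and pyridine gives methyl (E)-3-(3,4,5-trimethoxyphenyl)prop-2-en-1-yl carbonate F2. Iridium-catalysed allylic etherification of F2 with phenol 1 follows, using [Ir(cod)Cl]2 and the phosphoramidite O,O'-(1,1'-binaphthalene-2,2'-diyl)-N,N-bis(1-phenylethyl)phosphoramidite in THF at rt, with the ligand enantiomer chosen for the S product. It should give the branched ether 2,4-dimethoxy-6-{[(1S)-1-(3,4,5-trimethoxyphenyl)prop-2-en-1-yl]oxy}benzaldehyde F3; the methoxide released from the carbonate serves as base. Wittig methylenation with Ph3P=CH2 in THF at −78 to 0 °C gives 2-ethenyl-1,5-dimethoxy-3-{[(1S)-1-(3,4,5-trimethoxyphenyl)prop-2-en-1-yl]oxy}benzene F4. Ring-closing metathesis with RuCl2(H2IMes)(PCy3)(=CHPh) in CH2Cl2 at 40 °C closes C3=C4 and gives 7. This detour also bypasses step 2, at the cost of three extra steps.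

**Step 2.**
- What may go wrong: thermal 6π-electrocyclic opening of the 2H-chromene ring to an ortho-quinone methide and reclosure would racemise C2 in 6 or 7 at the temperature the decarbonylation needs. Double-bond migration towards C2=C3 through rhodium hydride species would have the same effect. The crowded, trisubstituted enal may also decarbonylate only sluggishly.
- Fallback (sets out from 6, rejoins at 10): the alkene is removed before the carbon is taken out. Conjugate reduction of 6 with [(Ph3P)CuH]6 in wet THF gives (2S)-5,7-dimethoxy-2-(3,4,5-trimethoxyphenyl)chroman-3-carbaldehyde F5 as C3 epimers. This saturated aldehyde cannot ring-open electrocyclically and should decarbonylate more readily with RhCl(PPh3)3 in PhMe at 80 °C, giving (2S)-5,7-dimethoxy-2-(3,4,5-trimethoxyphenyl)chroman F6. Benzylic oxidation with DDQ (2.5 equiv) in CH2Cl2/H2O at rt then gives 10 directly. Hydride abstraction is directed to C4 by O1, C5–OMe and C7–OMe, as in the known C4 functionalisation of 5,7-dialkoxyflavans; water captures the cation and the resulting alcohol is oxidised further.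

**Step 3.**
- What may go wrong: hydrogen abstraction or autoxidation at C2–H, which is allylic, benzylic and α to oxygen, by peroxyl radicals would lead towards flavylium-type products. A second hydrogen-atom transfer to the C4 radical would over-reduce it to the chroman when oxygen delivery is poor. Hydroperoxide 8 could also fragment if traces of acid are present.
- Fallback (sets out from 7, rejoins at 9): a two-electron hydrometalation replaces the radical hydration. Rhodium-catalysed hydroboration of the vinylarene with catecholborane, [Rh(cod)2]BF4 and 1,4-bis(diphenylphosphino)butane in THF at −20 °C to rt places boron at the benzylic carbon, the known regiochemistry for styrene-type alkenes with cationic rhodium phosphine catalysts. It should give (2S)-4-(1,3,2-benzodioxaborol-2-yl)-5,7-dimethoxy-2-(3,4,5-trimethoxyphenyl)chroman F7. Oxidation with H2O2 and aqueous NaOH at 0 °C then gives 9.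

## Further compounds

F1 | step 1 | (E)-3-(3,4,5-trimethoxyphenyl)prop-2-en-1-ol | COc1cc(/C=C/CO)cc(OC)c1OC
F2 | step 1 | methyl (E)-3-(3,4,5-trimethoxyphenyl)prop-2-en-1-yl carbonate | COC(=O)OC/C=C/c1cc(OC)c(OC)c(OC)c1
F3 | step 1 | 2,4-dimethoxy-6-{[(1S)-1-(3,4,5-trimethoxyphenyl)prop-2-en-1-yl]oxy}benzaldehyde | COc1cc(OC)c(C=O)c(c1)O[C@H](c1cc(OC)c(OC)c(OC)c1)C=C
F4 | step 1 | 2-ethenyl-1,5-dimethoxy-3-{[(1S)-1-(3,4,5-trimethoxyphenyl)prop-2-en-1-yl]oxy}benzene | COc1cc(OC)c(C=C)c(c1)O[C@H](c1cc(OC)c(OC)c(OC)c1)C=C
F5 | step 2 | (2S)-5,7-dimethoxy-2-(3,4,5-trimethoxyphenyl)chroman-3-carbaldehyde (C3 epimers) | COc1cc(OC)c2c(c1)O[C@H](c1cc(OC)c(OC)c(OC)c1)C(C=O)C2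
F6 | step 2 | (2S)-5,7-dimethoxy-2-(3,4,5-trimethoxyphenyl)chroman | COc1cc(OC)c2c(c1)O[C@H](c1cc(OC)c(OC)c(OC)c1)CC2
F7 | step 3 | (2S)-4-(1,3,2-benzodioxaborol-2-yl)-5,7-dimethoxy-2-(3,4,5-trimethoxyphenyl)chroman (C4 epimers) | COc1cc(OC)c2c(c1)O[C@H](c1cc(OC)c(OC)c(OC)c1)CC2B1Oc2ccccc2O1
A1 | alternative 1 | methyl 3-oxo-4-[(2S)-4-oxo-2-(3,4,5-trimethoxyphenyl)-3,4-dihydro-2H-pyran-6-yl]butanoate | O=C1C=C(CC(=O)CC(=O)OC)O[C@H](c2cc(OC)c(OC)c(OC)c2)C1
A2 | alternative 1 | (2S)-5,7-dihydroxy-2-(3,4,5-trimethoxyphenyl)chroman-4-one | Oc1cc(O)c2c(c1)O[C@H](c1cc(OC)c(OC)c(OC)c1)CC2=O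
A3 | alternative 2 | 2-(2-fluoro-4,6-dimethoxyphenyl)-1,3-dithiane | COc1cc(F)c(C2SCCCS2)c(OC)c1
A4 | alternative 2 | (R)-2-(3,4,5-trimethoxyphenyl)oxirane | COc1cc(cc(OC)c1OC)[C@@H]1CO1
A5 | alternative 2 | (2S)-5,7-dimethoxy-2-(3,4,5-trimethoxyphenyl)spiro[chromane-4,2'-[1,3]dithiane] | COc1cc(OC)c2c(c1)O[C@H](c1cc(OC)c(OC)c(OC)c1)CC21SCCCS1
A6 | alternative 3 | tert-butyl[(1-{2,4-dimethoxy-6-[(1S)-1-(3,4,5-trimethoxyphenyl)prop-2-en-1-yl]oxyphenyl}ethenyl)oxy]dimethylsilane | COc1cc(OC)c(C(=C)O[Si](C)(C)C(C)(C)C)c(c1)O[C@H](c1cc(OC)c(OC)c(OC)c1)C=C
A7 | alternative 3 | (2S)-4-(tert-butyldimethylsilyloxy)-5,7-dimethoxy-2-(3,4,5-trimethoxyphenyl)-2H-chromene | COc1cc(OC)c2c(c1)O[C@H](c1cc(OC)c(OC)c(OC)c1)C=C2O[Si](C)(C)C(C)(C)C
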